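**Plan**

- Retrosynthetic cuts, in order: (a) the cinnamate C=C (Horner–Wadsworth–Emmons between a C4 aldehyde and a danshensu phosphonoacetate), (b) the O1–C2 bond of the dihydrofuran, (c) the C3–CH2 bond between the ring A arylacetate and the ring B benzyl unit.
- Enabling feature: C2 is benzylic to ring B and para to its 4-hydroxyl, so a 4-hydroxybenzyl group can be oxidised there to a para-quinone methide that the C7a hydroxyl of ring A captures.
- Forward: both core rings come from protocatechualdehyde. Ring A gains its two-carbon arm by O-allylation, Claisen rearrangement and alkene cleavage; the rings are joined by an auxiliary-controlled benzylation; the dihydrofuran (the only ring made) closes in the DDQ step; the danshensu acrylate is attached last and all benzyl-type groups leave together.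
- Stereochemistry: C3 from the (R)-4-benzyl-2-oxazolidinone alkylation, C2 from C3 in the trans-selective closure, the lactate carbon from (R)-danshensu, the (E)-alkene from the stabilised phosphonate.

Key step: step 17

Remark: danshensu is taken as the free (R)-acid; its sodium salt would enter step 18 with one equivalent less of K2CO3.

**Route**

Step 1
Reactants: 1 3,4-dihydroxybenzaldehyde (protocatechualdehyde)
Product: 2 4-(benzyloxy)-3-hydroxybenzaldehyde
Conditions: BnCl (1.0 equiv), NaHCO3, NaI (cat.), DMF, 40 °C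
Reagents that add atoms: benzyl chloride ClCc1ccccc1
Why: Williamson etherification under weak-base control, in which NaHCO3 ionises only the more acidic 4-hydroxyl (para to the formyl group), so monobenzylation should fall on O4.

Step 2
Reactants: 2 4-(benzyloxy)-3-hydroxybenzaldehyde; 3 allyl bromide
Product: 4 3-(allyloxy)-4-(benzyloxy)benzaldehyde
Conditions: K2CO3, DMF, rt
Reagents that add atoms: none
Why: Williamson O-allylation of the remaining phenoxide with a reactive allylic halide is a standard SN2 etherification.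

Step 3
Reactants: 4 3-(allyloxy)-4-(benzyloxy)benzaldehyde
Product: 6 2-allyl-4-(benzyloxy)-3-hydroxybenzaldehyde, via ortho-dienone 5 (not isolated)
Conditions: PhNEt2, 195 °C
Reagents that add atoms: none
Why: Aromatic Claisen rearrangement ([3,3]-sigmatropic shift) can deliver the allyl group only to C2 because the other ortho position carries the benzyloxy group, and the dienone 5 tautomerises to the phenol.

Step 4
Reactants: 6 2-allyl-4-(benzyloxy)-3-hydroxybenzaldehyde
Product: 7 2-allyl-6-(benzyloxy)-3-(5,5-dimethyl-1,3-dioxan-2-yl)phenol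
Conditions: neopentyl glycol, PPTS (cat.), PhMe, reflux, Dean–Stark
Reagents that add atoms: 2,2-dimethylpropane-1,3-diol OCC(C)(C)CO
Why: Acid-catalysed acetalisation with azeotropic removal of water masks the aldehyde as a 2-aryl-1,3-dioxane, the acetal class that tolerates bases, enolates and buffered chlorite, and it is done before the MOM ether is present so that no acid meets that group.

Step 5
Reactants: 7 2-allyl-6-(benzyloxy)-3-(5,5-dimethyl-1,3-dioxan-2-yl)phenol
Product: 8 2-[2-allyl-4-(benzyloxy)-3-(methoxymethoxy)phenyl]-5,5-dimethyl-1,3-dioxane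
Conditions: NaH, THF, 0 °C; MOMCl, 0 °C → rt
Reagents that add atoms: chloromethyl methyl ether COCCl
Why: Williamson-type alkylation of the sodium phenoxide with the highly reactive chloromethyl ether should protect even this flanked ring A phenol as a base-stable, acid-labile MOM ether.

Step 6
Reactants: 8 2-[2-allyl-4-(benzyloxy)-3-(methoxymethoxy)phenyl]-5,5-dimethyl-1,3-dioxane
Product: 10 2-[3-(benzyloxy)-6-(5,5-dimethyl-1,3-dioxan-2-yl)-2-(methoxymethoxy)phenyl]acetaldehyde, via vicinal diol 9 (not isolated)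
Conditions: OsO4 (cat.), NaIO4, 2,6-lutidine, dioxane/H2O, rt; used crude
Reagents that add atoms: osmium tetroxide O=[Os](=O)(=O)=O (catalytic oxygen carrier); sodium periodate [Na+].[O-]I(=O)(=O)=O
Why: Lemieux–Johnson oxidation (dihydroxylation to diol 9, then periodate glycol cleavage, with 2,6-lutidine keeping the medium non-acidic) shortens the allyl group by one carbon to the arylacetaldehyde.

Step 7
Reactants: 10 2-[3-(benzyloxy)-6-(5,5-dimethyl-1,3-dioxan-2-yl)-2-(methoxymethoxy)phenyl]acetaldehyde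
Product: 11 2-[3-(benzyloxy)-6-(5,5-dimethyl-1,3-dioxan-2-yl)-2-(methoxymethoxy)phenyl]acetic acid
Conditions: NaClO2, NaH2PO4, 2-methyl-2-butene, t-BuOH/H2O, 0 °C; work-up at pH 4–5
Reagents that add atoms: sodium chlorite [Na+].[O-]Cl=O
Why: Pinnick oxidation converts the enolisable aldehyde into the acid without touching benzyl ethers, and buffered chlorite at 0 °C is a medium that 2-aryl-1,3-dioxanes (as in para-methoxybenzylidene acetals) and MOM ethers normally survive.

Step 8
Reactants: 11 2-[3-(benzyloxy)-6-(5,5-dimethyl-1,3-dioxan-2-yl)-2-(methoxymethoxy)phenyl]acetic acid; 12 (R)-4-benzyl-2-oxazolidinone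
Product: 14 (R)-4-benzyl-3-{2-[3-(benzyloxy)-6-(5,5-dimethyl-1,3-dioxan-2-yl)-2-(methoxymethoxy)phenyl]acetyl}oxazolidin-2-one, via mixed pivalic anhydride 13 (not isolated)
Conditions: t-BuCOCl, Et3N, THF, −20 °C; then LiCl, 12, −20 °C → rt
Reagents that add atoms: none
Why: N-acylation of the oxazolidinone through the mixed pivalic anhydride with LiCl/Et3N activation is the standard mild way to load an Evans auxiliary and avoids strong base.

Step 9
Reactants: 1 3,4-dihydroxybenzaldehyde
Product: 15 3-hydroxy-4-(methoxymethoxy)benzaldehyde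
Conditions: MOMCl (1.05 equiv), K2CO3 (1.1 equiv), acetone, 0 °C → rt
Reagents that add atoms: chloromethyl methyl ether COCCl
Why: Weak-base Williamson alkylation again selects the more acidic 4-hydroxyl, which places the acid-labile group on the ring B oxygen para to the future benzylic carbon.

Step 10
Reactants: 15 3-hydroxy-4-(methoxymethoxy)benzaldehyde
Product: 16 3-(benzyloxy)-4-(methoxymethoxy)benzaldehyde
Conditions: BnBr, K2CO3, DMF, rt
Reagents that add atoms: benzyl bromide BrCc1ccccc1
Why: Williamson benzylation of the remaining phenol installs the ring B group that stays until the end.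

Step 11
Reactants: 16 3-(benzyloxy)-4-(methoxymethoxy)benzaldehyde
Product: 17 [3-(benzyloxy)-4-(methoxymethoxy)phenyl]methanol
Conditions: NaBH4, MeOH/THF, 0 °C
Reagents that add atoms: none
Why: Borohydride reduction of an aryl aldehyde to the benzylic alcohol is chemoselective and leaves both ethers untouched.

Step 12
Reactants: 17 [3-(benzyloxy)-4-(methoxymethoxy)phenyl]methanol
Product: 18 2-(benzyloxy)-4-(bromomethyl)-1-(methoxymethoxy)benzene
Conditions: CBr4, PPh3, CH2Cl2, 0 °C; used at once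
Reagents that add atoms: carbon tetrabromide BrC(Br)(Br)Br
Why: Appel bromination proceeds under neutral conditions, so the MOM ether survives and the reactive para-alkoxybenzyl bromide is obtained without acid.

Step 13
Reactants: 14 (R)-4-benzyl-3-{2-[3-(benzyloxy)-6-(5,5-dimethyl-1,3-dioxan-2-yl)-2-(methoxymethoxy)phenyl]acetyl}oxazolidin-2-one; 18 2-(benzyloxy)-4-(bromomethyl)-1-(methoxymethoxy)benzene
Product: 19 (R)-4-benzyl-3-{(2R)-2-[3-(benzyloxy)-6-(5,5-dimethyl-1,3-dioxan-2-yl)-2-(methoxymethoxy)phenyl]-3-[3-(benzyloxy)-4-(methoxymethoxy)phenyl]propanoyl}oxazolidin-2-one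
Conditions: NaN(SiMe3)2, THF, −78 °C; then 18, −78 → −30 °C
Reagents that add atoms: none
Why: Evans asymmetric alkylation, in which the chelated (Z)-sodium enolate is attacked by the benzylic bromide on the face away from the C4 benzyl group of the (R)-auxiliary, setting the (R) centre that becomes C3 (the same face selection by which arylacetyl imides of the (S)-auxiliary give (S)-2-arylpropanoates with MeI).

Step 14
Reactants: 19 (R)-4-benzyl-3-{(2R)-2-[3-(benzyloxy)-6-(5,5-dimethyl-1,3-dioxan-2-yl)-2-(methoxymethoxy)phenyl]-3-[3-(benzyloxy)-4-(methoxymethoxy)phenyl]propanoyl}oxazolidin-2-one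
Product: 21 (2R)-2-[3-(benzyloxy)-6-(5,5-dimethyl-1,3-dioxan-2-yl)-2-(methoxymethoxy)phenyl]-3-[3-(benzyloxy)-4-(methoxymethoxy)phenyl]propanoic acid, via peroxy acid 20 (not isolated)
Conditions: LiOH, H2O2, THF/H2O, 0 °C; Na2SO3 (aq); HCl (1 M) to pH 4
Reagents that add atoms: hydrogen peroxide OO
Why: Hydroperoxide cleavage of the imide, in which the small and weakly basic LiOOH attacks the exocyclic carbonyl even of hindered imides at 0 °C without epimerising the α-aryl centre, and sulfite reduces the peroxy acid 20 to the acid.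

Step 15
Reactants: 21 (2R)-2-[3-(benzyloxy)-6-(5,5-dimethyl-1,3-dioxan-2-yl)-2-(methoxymethoxy)phenyl]-3-[3-(benzyloxy)-4-(methoxymethoxy)phenyl]propanoic acid
Product: 22 methyl (2R)-2-[3-(benzyloxy)-6-(5,5-dimethyl-1,3-dioxan-2-yl)-2-(methoxymethoxy)phenyl]-3-[3-(benzyloxy)-4-(methoxymethoxy)phenyl]propanoate
Conditions: TMSCHN2, PhMe/MeOH, 0 °C
Reagents that add atoms: (trimethylsilyl)diazomethane C[Si](C)(C)C=[N+]=[N-]
Why: Esterification with a diazoalkane is neutral and fast, so the configurationally sensitive α-aryl centre never meets base.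

Step 16
Reactants: 22 methyl (2R)-2-[3-(benzyloxy)-6-(5,5-dimethyl-1,3-dioxan-2-yl)-2-(methoxymethoxy)phenyl]-3-[3-(benzyloxy)-4-(methoxymethoxy)phenyl]propanoate
Product: 23 methyl (2R)-2-[3-(benzyloxy)-6-formyl-2-hydroxyphenyl]-3-[3-(benzyloxy)-4-hydroxyphenyl]propanoate
Conditions: HCl (3 M aq), MeOH/THF, 45 °C
Reagents that add atoms: water O
Why: Acid-catalysed acetal solvolysis removes both MOM ethers and the dioxane in one operation, and acid in methanol is chosen over fluoride or base because the α-aryl ester does not epimerise under acid and methanol keeps the 2-hydroxyphenylacetic ester from closing to the benzofuranone.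

Step 17
Reactants: 23 methyl (2R)-2-[3-(benzyloxy)-6-formyl-2-hydroxyphenyl]-3-[3-(benzyloxy)-4-hydroxyphenyl]propanoate
Product: 25 methyl (2S,3S)-7-(benzyloxy)-2-[3-(benzyloxy)-4-hydroxyphenyl]-4-formyl-2,3-dihydro-1-benzofuran-3-carboxylate, via para-quinone methide 24 (not isolated)
Conditions: DDQ (1.05 equiv), CH2Cl2, 0 °C → rt
Reagents that add atoms: none
Why: DDQ forms a charge-transfer complex with the electron-rich ring B phenol and removes hydride from the benzylic CH2 para to its hydroxyl, giving para-quinone methide 24, whose exocyclic carbon is attacked by the ring A hydroxyl (oxa-1,6-addition) with rearomatisation of ring B. The closest known reactions are the DDQ cyclisation of 2'-hydroxyisoflavans to pterocarpans and the Ag2O or DDQ oxidation of 4-alkylphenols to quinone methides that are trapped by phenols in dihydrobenzofuran neolignan synthesis. The dihydrofuran closes in a 5-exo-trig mode, the attacked double bond lying outside the new ring. The new C2 centre is controlled by the existing C3 centre: the aryl group takes the face anti to the ester in the envelope transition state, and because the addition is reversible in the presence of the acidic hydroquinone the trans (2S,3S) isomer should accumulate. Three selectivities are needed: oxidation of ring B and not ring A, secured by the formyl group that makes the ring A phenol electron-poor; closure ahead of tautomerisation of 24 to the stilbene, secured by the five-membered reach of the nucleophile and the absence of base; and no second dehydrogenation to the benzofuran, secured by one equivalent of oxidant at low temperature and by the C3 ester, which makes the C2 hydride less available.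

Step 18
Reactants: 26 (R)-3-(3,4-dihydroxyphenyl)lactic acid (danshensu)
Product: 27 4-methoxybenzyl (2R)-3-{3,4-bis[(4-methoxybenzyl)oxy]phenyl}-2-hydroxypropanoate
Conditions: PMBCl (3.3 equiv), K2CO3, NaI (cat.), DMF, rt
Reagents that add atoms: 4-methoxybenzyl chloride COc1ccc(CCl)cc1
Why: Williamson alkylation with K2CO3 reaches the carboxylate and both phenoxides but not the far less acidic secondary alcohol, giving a danshensu unit whose three groups all ionise readily under BCl3.

Step 19
Reactants: 27 4-methoxybenzyl (2R)-3-{3,4-bis[(4-methoxybenzyl)oxy]phenyl}-2-hydroxypropanoate; 28 (diethoxyphosphoryl)acetic acid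
Product: 29 4-methoxybenzyl (2R)-3-{3,4-bis[(4-methoxybenzyl)oxy]phenyl}-2-{[(diethoxyphosphoryl)acetyl]oxy}propanoate
Conditions: DCC, DMAP (cat.), CH2Cl2, 0 °C → rt
Reagents that add atoms: none
Why: Steglich esterification acylates the secondary alcohol under near-neutral conditions that leave the lactate stereocentre alone.

Step 20
Reactants: 25 methyl (2S,3S)-7-(benzyloxy)-2-[3-(benzyloxy)-4-hydroxyphenyl]-4-formyl-2,3-dihydro-1-benzofuran-3-carboxylate; 29 4-methoxybenzyl (2R)-3-{3,4-bis[(4-methoxybenzyl)oxy]phenyl}-2-{[(diethoxyphosphoryl)acetyl]oxy}propanoate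
Product: 30 methyl (2S,3S)-7-(benzyloxy)-2-[3-(benzyloxy)-4-hydroxyphenyl]-4-[(1E)-3-{[(2R)-3-{3,4-bis[(4-methoxybenzyl)oxy]phenyl}-1-[(4-methoxybenzyl)oxy]-1-oxopropan-2-yl]oxy}-3-oxoprop-1-en-1-yl]-2,3-dihydro-1-benzofuran-3-carboxylate
Conditions: LiCl, i-Pr2NEt, MeCN, rt
Reagents that add atoms: none
Why: Horner–Wadsworth–Emmons olefination under Masamune–Roush conditions uses a base too weak to ionise the free phenol, open the dihydrofuran or epimerise C3 and the lactate carbon, and the stabilised phosphonate should give the (E)-alkene.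

Step 21
Reactants: 30 methyl (2S,3S)-7-(benzyloxy)-2-[3-(benzyloxy)-4-hydroxyphenyl]-4-[(1E)-3-{[(2R)-3-{3,4-bis[(4-methoxybenzyl)oxy]phenyl}-1-[(4-methoxybenzyl)oxy]-1-oxopropan-2-yl]oxy}-3-oxoprop-1-en-1-yl]-2,3-dihydro-1-benzofuran-3-carboxylate
Product: 31 monomethyl lithospermate
Conditions: BCl3 (excess), C6HMe5, CH2Cl2, −78 °C; MeOH quench
Reagents that add atoms: none
Why: Lewis-acid dealkylation with BCl3 and pentamethylbenzene as a non-Lewis-basic cation scavenger should cleave the two aryl benzyl ethers, the two aryl 4-methoxybenzyl ethers and the 4-methoxybenzyl ester at −78 °C, while the methyl ester, the cinnamate ester and the alkene (which rules out hydrogenolysis) are not attacked.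

**Compound list**

1 | 3,4-dihydroxybenzaldehyde (protocatechualdehyde) | O=Cc1ccc(O)c(O)c1 | starting material
2 | 4-(benzyloxy)-3-hydroxybenzaldehyde | O=Cc1ccc(OCc2ccccc2)c(O)c1 | intermediate
3 | allyl bromide | C=CCBr | starting material
4 | 3-(allyloxy)-4-(benzyloxy)benzaldehyde | O=Cc1ccc(OCc2ccccc2)c(OCC=C)c1 | intermediate
5 | 6-allyl-2-(benzyloxy)-5-formylcyclohexa-2,4-dien-1-one (racemic ortho-dienone) | O=CC1=CC=C(OCc2ccccc2)C(=O)C1CC=C | intermediate
6 | 2-allyl-4-(benzyloxy)-3-hydroxybenzaldehyde | O=Cc1ccc(OCc2ccccc2)c(O)c1CC=C | intermediate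
7 | 2-allyl-6-(benzyloxy)-3-(5,5-dimethyl-1,3-dioxan-2-yl)phenol | C=CCc1c(C2OCC(C)(C)CO2)ccc(OCc2ccccc2)c1O | intermediate
8 | 2-[2-allyl-4-(benzyloxy)-3-(methoxymethoxy)phenyl]-5,5-dimethyl-1,3-dioxane | C=CCc1c(C2OCC(C)(C)CO2)ccc(OCc2ccccc2)c1OCOC | intermediate
9 | 3-[3-(benzyloxy)-6-(5,5-dimethyl-1,3-dioxan-2-yl)-2-(methoxymethoxy)phenyl]propane-1,2-diol (racemic) | OCC(O)Cc1c(C2OCC(C)(C)CO2)ccc(OCc2ccccc2)c1OCOC | intermediate
10 | 2-[3-(benzyloxy)-6-(5,5-dimethyl-1,3-dioxan-2-yl)-2-(methoxymethoxy)phenyl]acetaldehyde | O=CCc1c(C2OCC(C)(C)CO2)ccc(OCc2ccccc2)c1OCOC | intermediate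
11 | 2-[3-(benzyloxy)-6-(5,5-dimethyl-1,3-dioxan-2-yl)-2-(methoxymethoxy)phenyl]acetic acid | OC(=O)Cc1c(C2OCC(C)(C)CO2)ccc(OCc2ccccc2)c1OCOC | intermediate
12 | (R)-4-benzyl-2-oxazolidinone | O=C1N[C@H](Cc2ccccc2)CO1 | starting material
13 | mixed anhydride of acid 11 and pivalic acid | CC(C)(C)C(=O)OC(=O)Cc1c(C2OCC(C)(C)CO2)ccc(OCc2ccccc2)c1OCOC | intermediate
14 | (R)-4-benzyl-3-{2-[3-(benzyloxy)-6-(5,5-dimethyl-1,3-dioxan-2-yl)-2-(methoxymethoxy)phenyl]acetyl}oxazolidin-2-one | O=C(Cc1c(C2OCC(C)(C)CO2)ccc(OCc2ccccc2)c1OCOC)N1[C@H](Cc2ccccc2)COC1=O | intermediate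
15 | 3-hydroxy-4-(methoxymethoxy)benzaldehyde | O=Cc1ccc(OCOC)c(O)c1 | intermediate
16 | 3-(benzyloxy)-4-(methoxymethoxy)benzaldehyde | O=Cc1ccc(OCOC)c(OCc2ccccc2)c1 | intermediate
17 | [3-(benzyloxy)-4-(methoxymethoxy)phenyl]methanol | OCc1ccc(OCOC)c(OCc2ccccc2)c1 | intermediate
18 | 2-(benzyloxy)-4-(bromomethyl)-1-(methoxymethoxy)benzene | BrCc1ccc(OCOC)c(OCc2ccccc2)c1 | intermediate
19 | (R)-4-benzyl-3-{(2R)-2-[3-(benzyloxy)-6-(5,5-dimethyl-1,3-dioxan-2-yl)-2-(methoxymethoxy)phenyl]-3-[3-(benzyloxy)-4-(methoxymethoxy)phenyl]propanoyl}oxazolidin-2-one | O=C([C@H](Cc1ccc(OCOC)c(OCc2ccccc2)c1)c1c(C2OCC(C)(C)CO2)ccc(OCc2ccccc2)c1OCOC)N1[C@H](Cc2ccccc2)COC1=O | intermediate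
20 | (2R)-2-[3-(benzyloxy)-6-(5,5-dimethyl-1,3-dioxan-2-yl)-2-(methoxymethoxy)phenyl]-3-[3-(benzyloxy)-4-(methoxymethoxy)phenyl]propaneperoxoic acid | OOC(=O)[C@H](Cc1ccc(OCOC)c(OCc2ccccc2)c1)c1c(C2OCC(C)(C)CO2)ccc(OCc2ccccc2)c1OCOC | intermediate
21 | (2R)-2-[3-(benzyloxy)-6-(5,5-dimethyl-1,3-dioxan-2-yl)-2-(methoxymethoxy)phenyl]-3-[3-(benzyloxy)-4-(methoxymethoxy)phenyl]propanoic acid | OC(=O)[C@H](Cc1ccc(OCOC)c(OCc2ccccc2)c1)c1c(C2OCC(C)(C)CO2)ccc(OCc2ccccc2)c1OCOC | intermediate
22 | methyl (2R)-2-[3-(benzyloxy)-6-(5,5-dimethyl-1,3-dioxan-2-yl)-2-(methoxymethoxy)phenyl]-3-[3-(benzyloxy)-4-(methoxymethoxy)phenyl]propanoate | COC(=O)[C@H](Cc1ccc(OCOC)c(OCc2ccccc2)c1)c1c(C2OCC(C)(C)CO2)ccc(OCc2ccccc2)c1OCOC | intermediate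
23 | methyl (2R)-2-[3-(benzyloxy)-6-formyl-2-hydroxyphenyl]-3-[3-(benzyloxy)-4-hydroxyphenyl]propanoate | COC(=O)[C@H](Cc1ccc(O)c(OCc2ccccc2)c1)c1c(C=O)ccc(OCc2ccccc2)c1O | intermediate
24 | methyl (2R)-2-[3-(benzyloxy)-6-formyl-2-hydroxyphenyl]-3-[3-(benzyloxy)-4-oxocyclohexa-2,5-dien-1-ylidene]propanoate (para-quinone methide, either alkene geometry) | COC(=O)[C@H](C=C1C=CC(=O)C(OCc2ccccc2)=C1)c1c(C=O)ccc(OCc2ccccc2)c1O | intermediate
25 | methyl (2S,3S)-7-(benzyloxy)-2-[3-(benzyloxy)-4-hydroxyphenyl]-4-formyl-2,3-dihydro-1-benzofuran-3-carboxylate | COC(=O)[C@H]1c2c(C=O)ccc(OCc3ccccc3)c2O[C@@H]1c1ccc(O)c(OCc3ccccc3)c1 | intermediate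
26 | (R)-3-(3,4-dihydroxyphenyl)lactic acid (danshensu) | O[C@H](Cc1ccc(O)c(O)c1)C(=O)O | starting material
27 | 4-methoxybenzyl (2R)-3-{3,4-bis[(4-methoxybenzyl)oxy]phenyl}-2-hydroxypropanoate | O[C@H](Cc1ccc(OCc2ccc(OC)cc2)c(OCc2ccc(OC)cc2)c1)C(=O)OCc1ccc(OC)cc1 | intermediate
28 | (diethoxyphosphoryl)acetic acid | CCOP(=O)(CC(=O)O)OCC | starting material
29 | 4-methoxybenzyl (2R)-3-{3,4-bis[(4-methoxybenzyl)oxy]phenyl}-2-{[(diethoxyphosphoryl)acetyl]oxy}propanoate | CCOP(=O)(CC(=O)O[C@H](Cc1ccc(OCc2ccc(OC)cc2)c(OCc2ccc(OC)cc2)c1)C(=O)OCc1ccc(OC)cc1)OCC | intermediate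
30 | methyl (2S,3S)-7-(benzyloxy)-2-[3-(benzyloxy)-4-hydroxyphenyl]-4-[(1E)-3-{[(2R)-3-{3,4-bis[(4-methoxybenzyl)oxy]phenyl}-1-[(4-methoxybenzyl)oxy]-1-oxopropan-2-yl]oxy}-3-oxoprop-1-en-1-yl]-2,3-dihydro-1-benzofuran-3-carboxylate | COC(=O)[C@H]1c2c(/C=C/C(=O)O[C@H](Cc3ccc(OCc4ccc(OC)cc4)c(OCc4ccc(OC)cc4)c3)C(=O)OCc3ccc(OC)cc3)ccc(OCc3ccccc3)c2O[C@@H]1c1ccc(O)c(OCc3ccccc3)c1 | intermediate
31 | monomethyl lithospermate, (2R)-3-(3,4-dihydroxyphenyl)-2-{[(2E)-3-[(2S,3S)-2-(3,4-dihydroxyphenyl)-7-hydroxy-3-(methoxycarbonyl)-2,3-dihydro-1-benzofuran-4-yl]prop-2-enoyl]oxy}propanoic acid | COC(=O)[C@H]1c2c(/C=C/C(=O)O[C@H](Cc3ccc(O)c(O)c3)C(=O)O)ccc(O)c2O[C@@H]1c1ccc(O)c(O)c1 | target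

**Step count and risks**

Total step count: 21. Longest linear sequence: 15 steps (steps 1–8, 13–17, 20 and 21).

Steps most likely to fail:

1. Step 17 (oxidative ring closure). The quinone methide may lose the C3 hydrogen and tautomerise to the stilbene, which would erase the stereocentre. The product may be dehydrogenated a second time to the benzofuran. The 2-hydroxyphenylacetic ester may lactonise before it is oxidised. Fallback: ionisation in place of oxidation, setting out from acid 11 and aldehyde 16 and returning at 25. Acid 11 is loaded onto (S)-4-benzyl-2-oxazolidinone as in step 8 to give the antipodal acyl oxazolidinone F1. Its dibutylboron (Z)-enolate (Bu2BOTf, i-Pr2NEt, CH2Cl2, −78 °C) adds to 16 in an Evans syn aldol reaction to give the aldol adduct F2. The boron aldol uses the enolate face opposite to that of the chelated alkylation, hence the antipodal auxiliary for the same C3 configuration. MeOMgBr in MeOH at 0 °C should give the hydroxy methyl ester F3. HCl in MeOH/THF/H2O then removes both MOM groups and the acetal and ionises the now para-hydroxybenzylic alcohol to the same quinone methide, which the ring A hydroxyl traps to give 25. No oxidant is present, so neither over-oxidation nor attack on ring A can occur.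

2. Step 13 (auxiliary-controlled benzylation). The enolate of the doubly ortho-substituted arylacetyl imide may alkylate sluggishly, with poor facial selectivity, or fragment by loss of the auxiliary before the bromide reacts. Fallback: asymmetric hydrogenation, setting out from acid 11 and aldehyde 16 and returning at 21. Perkin condensation (Ac2O, Et3N, 110 °C) should give the (E)-2,3-diarylacrylic acid F4. Homogeneous hydrogenation (H2, Ru(OAc)2(BINAP), MeOH), with the ligand antipode that a trial reduction shows to give the (R)-acid, leads to 21. The benzyl ethers are not touched by this homogeneous ruthenium catalyst.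

3. Step 21 (global dealkylation). The Lewis acid may also ionise the benzylic C2–O1 bond of the dihydrofuran (ring opening and capture by the scavenger), cleavage of the five groups may stop part-way, and the free polyphenol acid is sensitive during isolation. Fallback: deprotection before olefination, setting out from 25 and 27 and returning at 31. Hydrogenolysis of 25 (H2, Pd/C, EtOAc, rt, stopped after uptake of two equivalents) is possible because no alkene is present yet and should give the triphenol aldehyde F5. Alcohol 27 is acylated with Meldrum's acid (PhMe, 90 °C) to the protected malonate half ester F6, and hydrogenolysis (H2, Pd/C, EtOAc/MeOH) gives the unprotected malonate half ester F7. Knoevenagel–Doebner condensation of F5 with F7 (pyridine, piperidine cat., 50 °C) forms the (E)-cinnamate with decarboxylation and gives 31 directly, so no Lewis acid meets the dihydrobenzofuran.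

**Further compounds**

F1 | step 17 | (S)-4-benzyl-3-{2-[3-(benzyloxy)-6-(5,5-dimethyl-1,3-dioxan-2-yl)-2-(methoxymethoxy)phenyl]acetyl}oxazolidin-2-one | O=C(Cc1c(C2OCC(C)(C)CO2)ccc(OCc2ccccc2)c1OCOC)N1[C@@H](Cc2ccccc2)COC1=O
F2 | step 17 | (S)-4-benzyl-3-{(2S,3S)-2-[3-(benzyloxy)-6-(5,5-dimethyl-1,3-dioxan-2-yl)-2-(methoxymethoxy)phenyl]-3-[3-(benzyloxy)-4-(methoxymethoxy)phenyl]-3-hydroxypropanoyl}oxazolidin-2-one | O=C([C@H]([C@H](O)c1ccc(OCOC)c(OCc2ccccc2)c1)c1c(C2OCC(C)(C)CO2)ccc(OCc2ccccc2)c1OCOC)N1[C@@H](Cc2ccccc2)COC1=O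
F3 | step 17 | methyl (2S,3S)-2-[3-(benzyloxy)-6-(5,5-dimethyl-1,3-dioxan-2-yl)-2-(methoxymethoxy)phenyl]-3-[3-(benzyloxy)-4-(methoxymethoxy)phenyl]-3-hydroxypropanoate | COC(=O)[C@H]([C@H](O)c1ccc(OCOC)c(OCc2ccccc2)c1)c1c(C2OCC(C)(C)CO2)ccc(OCc2ccccc2)c1OCOC
F4 | step 13 | (2E)-2-[3-(benzyloxy)-6-(5,5-dimethyl-1,3-dioxan-2-yl)-2-(methoxymethoxy)phenyl]-3-[3-(benzyloxy)-4-(methoxymethoxy)phenyl]prop-2-enoic acid | OC(=O)/C(=C/c1ccc(OCOC)c(OCc2ccccc2)c1)c1c(C2OCC(C)(C)CO2)ccc(OCc2ccccc2)c1OCOC
F5 | step 21 | methyl (2S,3S)-2-(3,4-dihydroxyphenyl)-4-formyl-7-hydroxy-2,3-dihydro-1-benzofuran-3-carboxylate | COC(=O)[C@H]1c2c(C=O)ccc(O)c2O[C@@H]1c1ccc(O)c(O)c1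
F6 | step 21 | 3-{[(2R)-3-{3,4-bis[(4-methoxybenzyl)oxy]phenyl}-1-[(4-methoxybenzyl)oxy]-1-oxopropan-2-yl]oxy}-3-oxopropanoic acid | OC(=O)CC(=O)O[C@H](Cc1ccc(OCc2ccc(OC)cc2)c(OCc2ccc(OC)cc2)c1)C(=O)OCc1ccc(OC)cc1
F7 | step 21 | (2R)-2-[(carboxyacetyl)oxy]-3-(3,4-dihydroxyphenyl)propanoic acid | OC(=O)CC(=O)O[C@H](Cc1ccc(O)c(O)c1)C(=O)O
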